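**Assumption:** the target SMILES has no stereocentre and the molecule is achiral, so there is no enantiomer to control; "single enantiomer" is taken as the one compound drawn.

## Retrosynthetic overview

- The benzene ring is never built. It is bought as 3,4-dihydroxybenzaldehyde (1), and the three C–Br bonds disconnect to 1 + Br2, giving aldehyde 2.
- The only ring formed is the pyrrolidin-2-one, closed last. The amide N–C(=O) bond opens to an N-benzyl γ-aminobutanoate, and the benzylic C–N bond (at the C=N level) leads back to 2 + GABA methyl ester hydrochloride (3).
- This follows the presumed biogenesis in one flask: the tyrosine-derived tribromo-dihydroxybenzyl unit is joined to the nitrogen of glutamate-derived GABA, then the γ-lactam closes (aldimine 4 → amino ester 5 → target 6). No protecting groups are used.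

## Route

Step 1
Reactants: 1 3,4-dihydroxybenzaldehyde
Product: 2 2,3,6-tribromo-4,5-dihydroxybenzaldehyde
Conditions: Br2 (3.6 equiv), glacial AcOH, rt then 65 °C; pour into ice-cold aq NaHSO3, filter
Reagents that add atoms: bromine, BrBr
Why: Exhaustive electrophilic aromatic bromination: each of the three free positions of 1 is ortho or para to a free catechol OH, so the ring should take three Br much as catechol takes four with Br2 in AcOH, while the formyl group and the anhydrous acidic medium hold back quinone formation and ipso-bromodeformylation; no stereocentre arises.

Step 2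
Reactants: 2 2,3,6-tribromo-4,5-dihydroxybenzaldehyde; 3 methyl 4-aminobutanoate hydrochloride
Product: 6 1-[(2,3,6-tribromo-4,5-dihydroxyphenyl)methyl]pyrrolidin-2-one, via aldimine 4 (not isolated), via amino ester 5 (not isolated)
Conditions: 3 (1.4 equiv), Et3N (2.5 equiv), 3 Å molecular sieves, MeOH, rt, 6 h; NaBH4 (1.5 equiv), 0 °C to rt, 1 h; then 65 °C, 16 h, argon; 1 M HCl work-up (pH 3), EtOAc
Reagents that add atoms: none
Why: Reductive amination followed by 5-exo-trig lactamization of a γ-amino ester: the amine of 3 condenses with the doubly ortho-brominated aldehyde to the (E)-aldimine 4, NaBH4 in MeOH reduces the C=N bond but neither the methyl ester nor the aryl C–Br bonds, and in the basic borate medium the free secondary amine of 5 closes irreversibly onto the ester with loss of MeOH, the catechol being held as its borate complex until the acidic work-up; no stereocentre is formed and the product is achiral.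

## Compound list

1 | 3,4-dihydroxybenzaldehyde | O=Cc1ccc(O)c(O)c1 | starting material
2 | 2,3,6-tribromo-4,5-dihydroxybenzaldehyde | O=Cc1c(Br)c(O)c(O)c(Br)c1Br | intermediate
3 | methyl 4-aminobutanoate hydrochloride | COC(=O)CCCN.Cl | starting material
4 | methyl 4-{[(E)-(2,3,6-tribromo-4,5-dihydroxyphenyl)methylidene]amino}butanoate | COC(=O)CCC/N=C/c1c(Br)c(O)c(O)c(Br)c1Br | intermediate
5 | methyl 4-{[(2,3,6-tribromo-4,5-dihydroxyphenyl)methyl]amino}butanoate | COC(=O)CCCNCc1c(Br)c(O)c(O)c(Br)c1Br | intermediate
6 | 1-[(2,3,6-tribromo-4,5-dihydroxyphenyl)methyl]pyrrolidin-2-one | O=C1CCCN1Cc1c(Br)c(O)c(O)c(Br)c1Br | target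

## Step count and risk

Total step count: 2 (one isolation after step 1; step 2 is a single-flask cascade).
Longest linear sequence: 2 steps from 1.

The route has only two steps, so both are ranked, most fragile first.

1) Step 2. Imine formation at the hindered, phenoxide-deactivated aldehyde may be slow enough that free 3 cyclizes to pyrrolidin-2-one first. The lactam closure of 5 may also stall if the amine sits as an ammonium phenoxide zwitterion. The fallback sets out from 2 and returns at 6. Reduce 2 with NaBH4 in MeOH at 0 °C to the benzyl alcohol (2,3,6-tribromo-4,5-dihydroxyphenyl)methanol F1. Then heat F1 in neat pyrrolidin-2-one (O=C1CCCN1, commercial, about 10 equiv) with TsOH·H2O (10 mol %) at 90 °C under argon. The para-hydroxybenzyl alcohol ionizes to the para-quinone methide (the presumed biosynthetic electrophile), which is trapped at the lactam nitrogen with loss of water. O-alkylation is reversible under the acid, so the N-benzyl lactam 6 accumulates.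

2) Step 1. The third bromination, next to the formyl group, may stop at the dibromide. Forcing it may cause ipso-bromodeformylation to tetrabromocatechol. The fallback sets out from 1 and returns at 6 by inverting the order of events. Treat 1 with 3 under the conditions of step 2. This passes through the aldimine methyl 4-{[(E)-(3,4-dihydroxyphenyl)methylidene]amino}butanoate F2 and the amino ester methyl 4-{[(3,4-dihydroxyphenyl)methyl]amino}butanoate F3, neither isolated, to the lactam 1-[(3,4-dihydroxyphenyl)methyl]pyrrolidin-2-one F4. Then brominate F4 with Br2 (3.1 equiv) in AcOH at rt. The ring is now an electron-rich 4-alkylcatechol without the deactivating formyl group, so its three free positions are filled under mild conditions to give 6 directly.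

## Further compounds

F1 | step 2 | (2,3,6-tribromo-4,5-dihydroxyphenyl)methanol | OCc1c(Br)c(O)c(O)c(Br)c1Br
F2 | step 1 | methyl 4-{[(E)-(3,4-dihydroxyphenyl)methylidene]amino}butanoate | COC(=O)CCC/N=C/c1ccc(O)c(O)c1
F3 | step 1 | methyl 4-{[(3,4-dihydroxyphenyl)methyl]amino}butanoate | COC(=O)CCCNCc1ccc(O)c(O)c1
F4 | step 1 | 1-[(3,4-dihydroxyphenyl)methyl]pyrrolidin-2-one | O=C1CCCN1Cc1ccc(O)c(O)c1
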